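The equilibrium constant of the binding step times the charge of G comes to 2.60, and from this number and the step's rate constant we reckon where the binding levels off and how fast it gets there.

    D → E (k1 = 0.023 s⁻¹)
    G → L (k2 = 0.025 s⁻¹)
    L + E ⇌ L.E (K3 = 260 L mol⁻¹, k3 = 0.64 L mol⁻¹ s⁻¹)

| flask | G | D | time | remark |
|---|---|---|---|---|
| Saturday's | 10 mM (fed, over 4.00 min) | 1.10 equiv | 8.0 min | all but G at the start; G goes in evenly over 4.00 min, the run ends at 8.0 min |
| Wednesday's | 10 mM | 1.10 equiv | 8.0 min | a closed flask charged with all of it at once and left for 8.0 min |
| Monday's | 10 mM | 1.10 equiv (fed, over 4.00 min) | 8.0 min | a stirred flask in which D is dosed at a steady rate over 4.00 min without added volume, worked up at 8.0 min |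
| Tuesday's | 10 mM | 1.10 equiv |  | one stirred flow tank at steady state, fed with the mixture as stated, mean residence time 8.0 min |

* the set-up with the highest amount of L at the outlet or at the end, in percent of the G put in ("none" if the first two lie within 2 percentage points) (Saturday's / Wednesday's / Monday's / Tuesday's / none)
* amount of L at the outlet or at the end, in percent of the G put in, Saturday's
* amount of L at the outlet or at the end, in percent of the G put in, Wednesday's
* amount of L at the outlet or at the end, in percent of the G put in, Monday's
* amount of L at the outlet or at the end, in percent of the G put in, Tuesday's

Let x be free L as a fraction of the G charged, once G and D have reacted. Free E is then x plus the excess of D, 0.100, and L.E is the remainder of the charge. The equilibrium condition gives x = 42.4%.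

Linearising about that end point gives the binding lifetime, or relaxation time, 1.96 min: the time in which a small excess of L over x shrinks by the natural factor. G and D last 0.667 min and 0.725 min, so as a rough first step we count them as instant because both are shorter than that lifetime. We also apply the decay roughly to the whole starting excess, the charge less x.

Wednesday's flask has 4.09 lifetimes, which gives 43.3%. In Saturday's and Monday's, dosing delays the mean arrival of the dosed charge by 2.00 min, leaving 3.07 lifetimes, so Saturday's gives 45.0% and Monday's, by the same count, 45.0%. Tuesday's tank spreads its residence times around their mean, and averaging the decay over that spread divides the excess by one plus the lifetimes counted: 53.7%. On this reckoning the winner is Tuesday's.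

The forecast gave 45%, 43.5%, 45.2% and 50.4% in the order Saturday's, Wednesday's, Monday's, Tuesday's, with Tuesday's ahead, on the ground that “its steady-state outflow keeps binding further from equilibrium”; its tank figure is lower than ours.

The simulation gives 45.8%, 43.6%, 46.0% and 50.4% in the same order, Tuesday's standing highest, and our tank figure is 3.3 percentage points too high.

Now take a neighbour like Saturday's flask but with 25 mM of G. The equilibrium constant times the charge becomes 6.50, so the reckoned end point falls to 28.5%. The lifetime shortens to 1.26 min. Counting 4.75 lifetimes from the mean arrival, we expect 29.2% of L. That flask reads 29.7% of L at 8.00 min, with L.E at 70.3%.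

The constants used here are those of an exercise; the result is computed.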